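Everything rests on cutting both C3'–prenyl bonds of ring B. Ring B has one carbon, C3', that holds neither the isobutyryl group (C5') nor ring A (C1'); in the target it is quaternary, bears two identical prenyl chains and is flanked by the oxygen-bearing C2' and C4', which is what a phloroglucinol gives when one position is alkylated twice. One operation therefore attaches both chains and dearomatises ring B. The precursor is an aromatic isobutyrylphloroglucinol whose C2' oxygen is tied to C1 of ring A in a cis-fused dihydrobenzofuran. This tether fixes the C1/C2 relationship and is released last by hydroxide attack at C2', which leaves the C1–O bond intact.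

Key step: step 7

**Remarks on the chemistry**
- Labels: ring A is the cyclohexane ring, numbered as a p-menthane. C1 carries methyl and oxygen, C2 is bonded to ring B, and C4 carries isopropenyl. Ring B runs C1' (bonded to C2), C2' (O), C3' (diprenyl), C4' (O), C5' (isobutyryl), C6' (O). The target is (1R,2R,4S), with ring B, the C1 oxygen and isopropenyl all on one face of ring A.
- Assumption: the enol and keto forms of the triketone part of ring B interconvert freely, so the drawn tautomer serves only for bookkeeping.
- A palladium-catalysed etherification of a carvyl carbonate is deliberately not used. The η3-carvyl palladium complex, like the free carvyl cation, has a mirror plane through C1 and C4. With achiral ligands it would therefore give racemic ether, whatever the purity of the carveol. The C6–O(aryl) bond is made instead by SN2 inversion of trans-carveol.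
- The same pseudo-symmetry allows a short entry. (S)-Carvone gives (1S,5R)-trans-carveol in two steps by epoxidation and carbonyl transposition. Its carbonyl carbon becomes C2, which later receives ring B, and C4 keeps the descriptor S. (R)-Carvone would need three steps: reduction, inversion and ester cleavage.

**Step 1**
Reactants: 1 phloroglucinol + 2 isobutyryl chloride
Product: 3 phloroisobutyrophenone (2-methyl-1-(2,4,6-trihydroxyphenyl)propan-1-one)
Conditions: AlCl3 (3.5 equiv), CH2Cl2/MeNO2, 0 → 40 °C; then cold 1 M HCl
Reagents that add atoms: none
Why: Friedel–Crafts acylation of the threefold symmetric, strongly activated arene can give only one C-acyl isomer, and the chelated electron-withdrawing ketone should hold back a second acylation.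

**Step 2**
Reactants: 4 (S)-carvone
Product: 5 (1S,4S,6S)-1-methyl-4-(prop-1-en-2-yl)-7-oxabicyclo[4.1.0]heptan-2-one (oxirane trans to isopropenyl)
Conditions: 30% H2O2, NaOH (0.3 equiv), MeOH, 0 °C
Reagents that add atoms: hydrogen peroxide, OO
Why: Weitz–Scheffer nucleophilic epoxidation touches only the enone because the isolated isopropenyl alkene does not accept hydroperoxide anion, and axial attack at C6 anti to the C4 isopropenyl group places the oxirane trans to it, which sets the C6–O configuration.

**Step 3**
Reactants: 5 carvone epoxide
Product: 8 (1S,5R)-trans-carveol (C6–OH trans to isopropenyl; C1=C2), via epoxy hydrazone 6 (not isolated), via hydroxy alkenyldiazene 7 (not isolated)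
Conditions: N2H4·H2O (2.5 equiv), AcOH (cat.), MeOH, 0 °C → rt, argon
Reagents that add atoms: none
Why: Wharton transposition, in which hydrazone 6 opens the oxirane to the alkenyldiazene 7, which loses N2 and leaves hydrogen on C2, so that the ketone oxygen is removed, the double bond moves to C1=C2 and the untouched C6–O bond keeps the trans relation to isopropenyl set in step 2.

**Step 4**
Reactants: 8 (1S,5R)-trans-carveol + 3 phloroisobutyrophenone
Product: 9 cis-carvyl aryl ether (1-[2,6-dihydroxy-4-{[(1R,5R)-2-methyl-5-(prop-1-en-2-yl)cyclohex-2-en-1-yl]oxy}phenyl]-2-methylpropan-1-one)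
Conditions: PPh3, DIAD, THF, 0 °C → rt (3 in 1.5-fold excess)
Reagents that add atoms: none
Why: Mitsunobu etherification, an SN2 displacement known for cyclohex-2-enols and phenols, in which the free and most acidic 4-OH of 3 (the two ortho hydroxyls are engaged with and shielded by the isobutyryl group) attacks the activated C6 from the face opposite the leaving oxygen, so that C6 is inverted and the aryloxy group comes to lie cis to isopropenyl without any symmetric allyl intermediate.

**Step 5**
Reactants: 9 cis-carvyl aryl ether
Product: 11 C-terpenyl acylphloroglucinol (2-methyl-1-{2,4,6-trihydroxy-3-[(1S,5S)-2-methyl-5-(prop-1-en-2-yl)cyclohex-2-en-1-yl]phenyl}propan-1-one), via ortho-dienone 10 (not isolated)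
Conditions: PhNEt2, 160 °C, sealed tube, argon
Reagents that add atoms: none
Why: Aromatic Claisen rearrangement, whose concerted suprafacial [3,3] shift carries ring B from the C6 oxygen to C2 on the same face of ring A (1,3-chirality transfer sets C2 cis to isopropenyl), after which dienone 10 enolises to the phenol; the two ortho positions of 9 are equivalent, and the basic solvent suppresses acid-induced ionisation to the achiral carvyl cation.

**Step 6**
Reactants: 11 C-terpenyl acylphloroglucinol
Product: 12 cis-fused dihydrobenzofuran acylphloroglucinol (1-[(5aR,8S,9aR)-1,3-dihydroxy-5a-methyl-8-(prop-1-en-2-yl)-5a,6,7,8,9,9a-hexahydrodibenzo[b,d]furan-2-yl]-2-methylpropan-1-one)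
Conditions: camphorsulfonic acid (0.2 equiv), CH2Cl2, 0 °C → rt, stopped at full conversion
Reagents that add atoms: none
Why: Acid-catalysed intramolecular Markovnikov hydroalkoxylation of an ortho-cyclohexenylphenol (5-exo closure), in which protonation at C6 gives the tertiary C1 cation next to the free C2' hydroxyl (the C6' hydroxyl is engaged with the neighbouring ketone), and because this oxygen is held on the face of ring A that carries ring B it can only form the cis-fused ring, which sets C1 as R, while catalytic acid at low temperature is chosen to spare the isopropenyl group, which has no internal nucleophile.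

**Step 7**
Reactants: 12 cis-fused dihydrobenzofuran acylphloroglucinol + 13 prenyl bromide
Product: 15 dihydrofuran-fused gem-diprenyl acyl cyclohexadienone ((5aR,8S,9aR)-1-hydroxy-2-isobutyryl-5a-methyl-4,4-bis(3-methylbut-2-enyl)-8-(prop-1-en-2-yl)-5a,6,7,8,9,9a-hexahydrodibenzo[b,d]furan-3(4H)-one), via monoprenyl dihydrobenzofuran 14 (not isolated)
Conditions: 13 (2.5 equiv), KOH (3 equiv), H2O, 0 °C → rt, argon; then cold 1 M HCl
Reagents that add atoms: none
Why: Aqueous KOH turns 12 into its bis(phenoxide), whose carbon nucleophilicity peaks at C3' (ortho to the C4' oxygen, para to the C6' oxygen); C3' displaces bromide from the primary carbon of 13 in an SN2 step and the dienone so formed loses its C3' proton to give aromatic 14. The same carbon, now prenyl-substituted, attacks a second molecule of 13, which makes C3' quaternary and gives 15, a dienone that cannot re-aromatise and remains as a stabilised, poorly nucleophilic enolate, so alkylation should stop there. The closest known reaction type is the base-mediated exhaustive C-prenylation of acylphloroglucinols to gem-diprenyl cyclohexadienones of the hop beta-acid type. No ring is closed and no stereocentre is created, because C3' carries two identical groups, and C1, C2 and C4 are spectators. The step needs C- over O-alkylation, which the hydrogen-bonding aqueous medium and the soft allylic bromide favour, and it needs C3' over C1' and C5' in the dearomatising event, since a substituent alone does not block a ring carbon: C1' is shielded by the secondary C2 and the concave cis-fused ring system, and the charge at C5' is drained into the chelated isobutyryl group.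

**Step 8**
Reactants: 15 dihydrofuran-fused gem-diprenyl acyl cyclohexadienone
Product: 16 target (3,5-dihydroxy-4-[(1R,2R,5S)-2-hydroxy-2-methyl-5-(prop-1-en-2-yl)cyclohexyl]-2-isobutyryl-6,6-bis(3-methylbut-2-enyl)cyclohexa-2,4-dien-1-one)
Conditions: 2 M KOH, H2O/1,4-dioxane, 80 °C, degassed, argon; then cold 1 M HCl to pH 4 and immediate extraction
Reagents that add atoms: potassium hydroxide (its oxygen ends on C2'), [K+].[OH-]
Why: Saponification of a vinylogous ester by addition–elimination, in which hydroxide adds to C2' (the beta carbon of the C2'=C1'–C6'=O unit) and the tertiary C1 alkoxide leaves, so that the C1–O bond is never broken and C1 stays R, the opening is made irreversible by deprotonation of the new vinylogous acid, and acid, which would re-close the ring or ionise C1, is avoided.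

**Compound list**
1 | phloroglucinol | Oc1cc(O)cc(O)c1 | starting material
2 | isobutyryl chloride | CC(C)C(Cl)=O | starting material
3 | phloroisobutyrophenone | CC(C)C(=O)c1c(O)cc(O)cc1O | intermediate
4 | (S)-carvone | C=C(C)[C@H]1CC=C(C)C(=O)C1 | starting material
5 | (1S,4S,6S)-carvone epoxide, oxirane trans to isopropenyl | C=C(C)[C@H]1C[C@@H]2O[C@]2(C)C(=O)C1 | intermediate
6 | hydrazone of 5 | C=C(C)[C@H]1C[C@@H]2O[C@]2(C)C(=NN)C1 | intermediate (not isolated)
7 | (1S,5R)-3-diazenyl-2-methyl-5-(prop-1-en-2-yl)cyclohex-2-en-1-ol | C=C(C)[C@H]1C[C@H](O)C(C)=C(N=N)C1 | intermediate (not isolated)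
8 | (1S,5R)-trans-carveol | C=C(C)[C@@H]1CC=C(C)[C@@H](O)C1 | intermediate
9 | 4-O-[(1R,5R)-cis-carvyl] ether of 3 | C=C(C)[C@@H]1CC=C(C)[C@H](Oc2cc(O)c(C(=O)C(C)C)c(O)c2)C1 | intermediate
10 | ortho-dienone from the [3,3] shift (C1' sp3, configuration there transient) | C=C(C)[C@H]1CC=C(C)[C@@H](C2C(=O)C=C(O)C(C(=O)C(C)C)=C2O)C1 | intermediate (not isolated)
11 | 3-[(1S,5S)-2-methyl-5-(prop-1-en-2-yl)cyclohex-2-en-1-yl]phloroisobutyrophenone | C=C(C)[C@H]1CC=C(C)[C@@H](c2c(O)cc(O)c(C(=O)C(C)C)c2O)C1 | intermediate
12 | (5aR,8S,9aR) cis-fused dihydrobenzofuran acylphloroglucinol | C=C(C)[C@H]1CC[C@@]2(C)Oc3cc(O)c(C(=O)C(C)C)c(O)c3[C@H]2C1 | intermediate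
13 | prenyl bromide | CC(C)=CCBr | starting material
14 | C3'-monoprenyl derivative of 12 | C=C(C)[C@H]1CC[C@@]2(C)Oc3c(CC=C(C)C)c(O)c(C(=O)C(C)C)c(O)c3[C@H]2C1 | intermediate (not isolated)
15 | dihydrofuran-fused gem-diprenyl acyl cyclohexadienone | C=C(C)[C@H]1CC[C@@]2(C)OC3=C([C@H]2C1)C(O)=C(C(=O)C(C)C)C(=O)C3(CC=C(C)C)CC=C(C)C | intermediate
16 | CNP0324849.1, (1R,2R,4S) in ring A numbering | C=C(C)[C@H]1CC[C@@](C)(O)[C@@H](C2=C(O)C(CC=C(C)C)(CC=C(C)C)C(=O)C(C(=O)C(C)C)=C2O)C1 | target

Total step count: 8
Longest linear sequence: 7 (steps 2 to 8, from (S)-carvone)

**Steps most likely to fail**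

**Step 7 (key step).**
- What may go wrong: alkylation at oxygen; a halt after the first prenylation, because the second attack has to build a quaternary carbon next to the ether ring; loss of 13 by hydrolysis; or dearomatising attack through C1'.
- Fallback (from 12, back at 15): the SN2 alkylation of a free phenoxide is replaced by a Tsuji–Trost type dearomative allylation with prenyl methyl carbonate and Pd(PPh3)4 in THF at 50 °C.
- The electrophile is then an η3-(1,1-dimethylallyl)palladium complex that is attacked at its CH2 end, and the methoxide released serves as the base.
- Prenyl aryl and enol ethers are re-ionised by zerovalent palladium, so O-alkylation becomes reversible and the material should drain through 14 into 15. No new compound is made on this way (F0).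

**Step 8.**
- What may go wrong: sluggish addition of hydroxide, because the substrate is present as its enolate. Under forcing conditions retro-Claisen loss of the isobutyryl group, autoxidation of the electron-rich dianion, or re-closure during acidification may take over.
- Fallback (from 11, back at 16): the ether tether is given up and the C1 oxygen is brought in from outside.
- Ac2O, pyridine and DMAP give the triacetate F1. In F1 no phenol can intercept a halonium ion, and ring B is deactivated towards bromination.
- NBS in aqueous acetone at 0 °C prefers the trisubstituted ring alkene of limonene-type dienes over isopropenyl. By the Fürst–Plattner rule it should give the trans-diaxial bromohydrin F2, with the bromonium ion on the face away from ring B, water entering at C1 on the face of ring B, and bromine at C6.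
- Bu3SnH and AIBN in toluene at 80 °C remove the bromine to give the tertiary alcohol triacetate F3.
- K2CO3 in MeOH frees the hydroxy-terpenyl phloroglucinol F4.
- F4 is then submitted to the same double C-prenylation with 13 and aqueous KOH, which leads directly to 16.

**Step 6.**
- What may go wrong: protonation of the isopropenyl group with migration of its double bond; closure through the C6' hydroxyl instead of the C2' hydroxyl; or acid-induced detachment of the allylic terpene unit from the electron-rich ring.
- Fallback (from 11, back at 12): proton-initiated closure is replaced by phenylselenoetherification followed by radical reduction.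
- N-(Phenylseleno)phthalimide with catalytic camphorsulfonic acid in CH2Cl2 at −78 → 0 °C forms seleniranium ions reversibly. Only the ring alkene has an internal nucleophile.
- Anti addition, with selenium at C6 on the face away from ring B and the C2' oxygen at C1 on the face of ring B, should give the cis-fused selenide F5.
- Bu3SnH and AIBN in toluene at 80 °C then give 12.

**Further compounds**
F0 | step 7 | none | none
F1 | step 8 | triacetate of 11 | C=C(C)[C@H]1CC=C(C)[C@@H](c2c(OC(C)=O)cc(OC(C)=O)c(C(=O)C(C)C)c2OC(C)=O)C1
F2 | step 8 | trans-diaxial bromohydrin (C1–OH cis to ring B, C6–Br trans to it) | C=C(C)[C@H]1C[C@H](Br)[C@@](C)(O)[C@@H](c2c(OC(C)=O)cc(OC(C)=O)c(C(=O)C(C)C)c2OC(C)=O)C1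
F3 | step 8 | tertiary alcohol triacetate | C=C(C)[C@H]1CC[C@@](C)(O)[C@@H](c2c(OC(C)=O)cc(OC(C)=O)c(C(=O)C(C)C)c2OC(C)=O)C1
F4 | step 8 | 3-[(1R,2R,5S)-2-hydroxy-2-methyl-5-(prop-1-en-2-yl)cyclohexyl]phloroisobutyrophenone | C=C(C)[C@H]1CC[C@@](C)(O)[C@@H](c2c(O)cc(O)c(C(=O)C(C)C)c2O)C1
F5 | step 6 | C6-phenylselanyl derivative of 12 (selenium trans to the ring oxygen) | C=C(C)[C@H]1C[C@H]([Se]c4ccccc4)[C@@]2(C)Oc3cc(O)c(C(=O)C(C)C)c(O)c3[C@H]2C1
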